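## Retrosynthetic overview

1. 18 ⇒ aldehyde 16. The (Z)-C3=C4 bond is made last, by a Peterson-type enyne olefination.
2. 16 ⇒ oxepene diol 14. Ring B (tetrahydrofuran, C6–O–C9) and C10–Br come from a transannular bromoetherification. C13–Br comes from invertive bromination of the 13R alcohol 12.
3. 12 ⇒ acyclic bis-homoallyl ether 11. Ring A (oxepene, C9=C10) is closed by ring-closing metathesis. C13–OH comes from Felkin–Anh reduction of ethyl ketone 10.
4. 10 ⇒ carbinol 5 + diazoester 7. The C7–O–C12 bond and the C12 centre are made by the proposed catalyst-controlled O–H insertion.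
5. 5 ⇒ (R)-butane-1,2,4-triol 1 (C6) plus asymmetric allylboration (C7). Ring order: A first, then B.

Atom labels follow the target chain: HC1≡C2–C3=C4–C5–C6(O)–C7(O)–C8–C9(O)–C10(Br)–C11–C12(O)–C13(Br)–C14–C15, with ether bridges C6–O–C9 and C7–O–C12. The target is 3Z,6R,7R,9R,10R,12R,13S.

Assumption: the (R) enantiomer of the spiro phosphoric acid in step 5 is taken as the one matched to 12R; the sense of induction is read from the first run, and the (S) acid is used if it is reversed.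

## Route

Step 1
Reactants: 1 (2R)-butane-1,2,4-triol
Product: 2 [(2R,4R)-2-(4-methoxyphenyl)-1,3-dioxan-4-yl]methanol
Conditions: 4-MeOC6H4CH(OMe)2 (1.1 equiv), camphorsulfonic acid (5 mol %), CH2Cl2, rt, 16 h
Reagents that add atoms: 4-methoxybenzaldehyde dimethyl acetal, COc1ccc(C(OC)OC)cc1
Why: Acid-catalysed transacetalisation under thermodynamic control favours the six-membered acetal across O4/O6 with both substituents equatorial, so the acetal carbon is set cis (2R) to the untouched C6 centre and only the C7 primary hydroxyl stays free.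

Step 2
Reactants: 2 [(2R,4R)-2-(4-methoxyphenyl)-1,3-dioxan-4-yl]methanol
Product: 3 (2R,4R)-2-(4-methoxyphenyl)-1,3-dioxane-4-carbaldehyde
Conditions: Dess–Martin periodinane, pyridine, CH2Cl2, 0 °C → rt
Reagents that add atoms: none
Why: Dess–Martin oxidation stops at the aldehyde under buffered, near-neutral conditions, so the acetal survives and the α-alkoxy centre C6 is not epimerised.

Step 3
Reactants: 3 (2R,4R)-2-(4-methoxyphenyl)-1,3-dioxane-4-carbaldehyde
Product: 5 (1R)-1-[(2R,4R)-2-(4-methoxyphenyl)-1,3-dioxan-4-yl]but-3-en-1-ol, via diisopinocampheylborinate ester 4 (not isolated)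
Conditions: B-allyldiisopinocampheylborane of the (−)-α-pinene series (1.3 equiv), Et2O, −78 °C; then 3 M NaOH, 30% H2O2, rt
Reagents that add atoms: B-allyldiisopinocampheylborane from (−)-α-pinene, C=CCB([C@H]1C[C@H]2C[C@@H]([C@@H]1C)C2(C)C)[C@H]1C[C@H]2C[C@@H]([C@@H]1C)C2(C)C
Why: Brown asymmetric allylboration runs through a closed chair Zimmerman–Traxler transition state in which the isopinocampheyl groups direct allyl to the aldehyde face that gives 7R (syn to the C6 oxygen), and alkaline peroxide then cleaves the boron bonds of 4.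

Step 4
Reactants: 6 ethyl 2-acetylpent-4-enoate (racemic)
Product: 7 ethyl 2-diazopent-4-enoate
Conditions: 4-acetamidobenzenesulfonyl azide (1.2 equiv), DBU (1.5 equiv), MeCN, 0 °C → rt
Reagents that add atoms: 4-acetamidobenzenesulfonyl azide, CC(=O)Nc1ccc(cc1)S(=O)(=O)N=[N+]=[N-]
Why: In this Regitz-type deacylative diazo transfer the enolate attacks the azide terminus and the triazene collapses with transfer of the acetyl group to the sulfonamide nitrogen, which leaves the α-allyl diazoester.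

Step 5
Reactants: 5 (1R)-1-[(2R,4R)-2-(4-methoxyphenyl)-1,3-dioxan-4-yl]but-3-en-1-ol; 7 ethyl 2-diazopent-4-enoate
Product: 8 ethyl (2R)-2-({(1R)-1-[(2R,4R)-2-(4-methoxyphenyl)-1,3-dioxan-4-yl]but-3-enyl}oxy)pent-4-enoate
Conditions: Rh2(O2CCPh3)4 (1 mol %), (R)-6,6'-bis(2,4,6-triisopropylphenyl)-1,1'-spirobiindane-7,7'-diyl hydrogen phosphate (5 mol %), 4 Å MS, CH2Cl2, −40 °C, 7 (2.5 equiv) added over 4 h
Reagents that add atoms: none
Why: Proposed new method: Rh2(O2CCPh3)4 turns 7 into an electrophilic rhodium carbenoid that is captured by the free C7 hydroxyl of 5 faster than by the unactivated terminal alkenes, the oxonium ylide relaxes to a ketene hemiacetal enol, and the chiral spiro phosphoric acid relays the proton to one enol face through a hydrogen-bonded cyclic transition state, so the C7–O–C12 bond and the 12R centre are made in one operation under catalyst control, while the bulky triphenylacetate ligands, the low temperature and the slow addition of excess 7 hold back the 1,2-hydride shift to ethyl pentadienoate and carbene dimerisation; the closest known reaction type is the enantioselective O–H insertion of α-aryl or α-methyl diazoesters into water, phenols and simple primary alcohols under dirhodium/chiral phosphoric acid or copper/bisoxazoline catalysis, which has not been shown for a hindered chiral secondary carbinol combined with an α-allyl diazoester that carries β-hydrogens.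

Step 6
Reactants: 8 ethyl (2R)-2-({(1R)-1-[(2R,4R)-2-(4-methoxyphenyl)-1,3-dioxan-4-yl]but-3-enyl}oxy)pent-4-enoate
Product: 9 (2R)-N-methoxy-N-methyl-2-({(1R)-1-[(2R,4R)-2-(4-methoxyphenyl)-1,3-dioxan-4-yl]but-3-enyl}oxy)pent-4-enamide
Conditions: MeONHMe·HCl (2.5 equiv), i-PrMgCl (5 equiv), THF, −20 °C
Reagents that add atoms: N,O-dimethylhydroxylamine hydrochloride, CNOC.Cl
Why: Weinreb amide formation by aminolysis of the ester with the magnesium amide is fast at −20 °C, where the α-alkoxy centre C12 is not enolised and the acetal and alkenes are inert.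

Step 7
Reactants: 9 (2R)-N-methoxy-N-methyl-2-({(1R)-1-[(2R,4R)-2-(4-methoxyphenyl)-1,3-dioxan-4-yl]but-3-enyl}oxy)pent-4-enamide
Product: 10 (4R)-4-({(1R)-1-[(2R,4R)-2-(4-methoxyphenyl)-1,3-dioxan-4-yl]but-3-enyl}oxy)hept-6-en-3-one
Conditions: EtMgBr (2 equiv), THF, −20 → 0 °C
Reagents that add atoms: ethylmagnesium bromide, CC[Mg]Br
Why: In the Weinreb ketone synthesis the five-membered magnesium chelate of the tetrahedral adduct persists until quench, so there is no over-addition and C12 stays intact while C14–C15 are attached.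

Step 8
Reactants: 10 (4R)-4-({(1R)-1-[(2R,4R)-2-(4-methoxyphenyl)-1,3-dioxan-4-yl]but-3-enyl}oxy)hept-6-en-3-one
Product: 11 (3R,4R)-4-({(1R)-1-[(2R,4R)-2-(4-methoxyphenyl)-1,3-dioxan-4-yl]but-3-enyl}oxy)hept-6-en-3-ol
Conditions: LiBH(s-Bu)3 (L-Selectride, 1.5 equiv), THF, −78 °C; then NaOH, H2O2, 0 °C
Reagents that add atoms: none
Why: Polar Felkin–Anh reduction with a bulky, non-chelating hydride attacks anti to the C12 alkoxy group past the C12 hydrogen and gives the syn 12R,13R alcohol.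

Step 9
Reactants: 11 (3R,4R)-4-({(1R)-1-[(2R,4R)-2-(4-methoxyphenyl)-1,3-dioxan-4-yl]but-3-enyl}oxy)hept-6-en-3-ol
Product: 12 (1R)-1-{(2R,7R)-7-[(2R,4R)-2-(4-methoxyphenyl)-1,3-dioxan-4-yl]-2,3,6,7-tetrahydrooxepin-2-yl}propan-1-ol
Conditions: second-generation Grubbs catalyst RuCl2(=CHPh)(PCy3)(H2IMes) (5 mol %), CH2Cl2 (2 mM), 40 °C
Reagents that add atoms: none
Why: Ring-closing metathesis of the only two alkenes, both terminal and homoallylic to the ether oxygen, closes the seven-membered ring A with a necessarily cis C9=C10 bond, is driven by loss of ethene, and touches no stereocentre.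

Step 10
Reactants: 12 (1R)-1-{(2R,7R)-7-[(2R,4R)-2-(4-methoxyphenyl)-1,3-dioxan-4-yl]-2,3,6,7-tetrahydrooxepin-2-yl}propan-1-ol
Product: 13 (2R,4R)-4-{(2R,7R)-7-[(1S)-1-bromopropyl]-2,3,6,7-tetrahydrooxepin-2-yl}-2-(4-methoxyphenyl)-1,3-dioxane
Conditions: CBr4 (3 equiv), P(n-C8H17)3 (3 equiv), 2,6-di-tert-butylpyridine, toluene, 70 °C
Reagents that add atoms: carbon tetrabromide, BrC(Br)(Br)Br
Why: In this Appel-type bromination the only free hydroxyl is turned into an alkoxyphosphonium ion that bromide displaces by SN2 in a non-polar medium, which inverts 13R to the required 13S.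

Step 11
Reactants: 13 (2R,4R)-4-{(2R,7R)-7-[(1S)-1-bromopropyl]-2,3,6,7-tetrahydrooxepin-2-yl}-2-(4-methoxyphenyl)-1,3-dioxane
Product: 14 (1R)-1-{(2R,7R)-7-[(1S)-1-bromopropyl]-2,3,6,7-tetrahydrooxepin-2-yl}propane-1,3-diol
Conditions: AcOH–THF–H2O (3:1:1), 45 °C
Reagents that add atoms: none
Why: Mild acid hydrolysis cleaves the electron-rich arylidene acetal through its stabilised oxocarbenium ion, while the dialkyl ether, the alkene and the secondary bromide are untouched.

Step 12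
Reactants: 14 (1R)-1-{(2R,7R)-7-[(1S)-1-bromopropyl]-2,3,6,7-tetrahydrooxepin-2-yl}propane-1,3-diol
Product: 15 2-{(1R,3R,5R,6R,8R)-5-bromo-3-[(1S)-1-bromopropyl]-2,7-dioxabicyclo[4.2.1]nonan-8-yl}ethanol
Conditions: NBS (1.1 equiv), MeCN, −20 °C → rt, dark
Reagents that add atoms: N-bromosuccinimide, O=C1CCC(=O)N1Br
Why: In this transannular bromoetherification the bromonium ion forms reversibly, but only the one on the face anti to the C7 side chain can be opened by the C6 hydroxyl at C9 through a five-membered 5-exo transition state, so anti addition sets 9R and 10R and closes ring B, whereas the primary hydroxyl would need a seven-membered ring.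

Step 13
Reactants: 15 2-{(1R,3R,5R,6R,8R)-5-bromo-3-[(1S)-1-bromopropyl]-2,7-dioxabicyclo[4.2.1]nonan-8-yl}ethanol
Product: 16 {(1R,3R,5R,6R,8R)-5-bromo-3-[(1S)-1-bromopropyl]-2,7-dioxabicyclo[4.2.1]nonan-8-yl}acetaldehyde
Conditions: Dess–Martin periodinane, pyridine, CH2Cl2, 0 °C → rt
Reagents that add atoms: none
Why: Dess–Martin oxidation gives the β-alkoxy aldehyde without base strong enough to cause β-elimination or loss of HBr.

Step 14
Reactants: 16 {(1R,3R,5R,6R,8R)-5-bromo-3-[(1S)-1-bromopropyl]-2,7-dioxabicyclo[4.2.1]nonan-8-yl}acetaldehyde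
Product: 17 (1R,3R,5R,6R,8R)-5-bromo-3-[(1S)-1-bromopropyl]-8-[(2Z)-5-(triisopropylsilyl)pent-2-en-4-ynyl]-2,7-dioxabicyclo[4.2.1]nonane
Conditions: 1,3-bis(triisopropylsilyl)propyne (1.5 equiv), n-BuLi (1.4 equiv), THF, −20 °C; then 16, −78 → 0 °C
Reagents that add atoms: 1,3-bis(triisopropylsilyl)propyne, CC(C)[Si](CC#C[Si](C(C)C)(C(C)C)C(C)C)(C(C)C)C(C)C
Why: In this Peterson olefination the very bulky α-silyl propargyl anion adds to the aldehyde through the less crowded arrangement, and spontaneous syn elimination of silanolate gives the (Z)-enyne, with addition at −78 °C being faster than enolisation or attack on the bromides.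

Step 15
Reactants: 17 (1R,3R,5R,6R,8R)-5-bromo-3-[(1S)-1-bromopropyl]-8-[(2Z)-5-(triisopropylsilyl)pent-2-en-4-ynyl]-2,7-dioxabicyclo[4.2.1]nonane
Product: 18 (1R,3R,5R,6R,8R)-5-bromo-3-[(1S)-1-bromopropyl]-8-[(2Z)-pent-2-en-4-ynyl]-2,7-dioxabicyclo[4.2.1]nonane (target)
Conditions: Bu4NF (1.2 equiv), THF, −20 → 0 °C, 20 min
Reagents that add atoms: none
Why: Fluoride-induced protodesilylation of the alkynylsilane is fast at low temperature, so the two secondary bromides and the Z alkene are left unchanged.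

## Compound list

1 | (2R)-butane-1,2,4-triol | OCC[C@@H](O)CO | starting material
2 | [(2R,4R)-2-(4-methoxyphenyl)-1,3-dioxan-4-yl]methanol | OC[C@H]1CCO[C@@H](c2ccc(OC)cc2)O1 | intermediate
3 | (2R,4R)-2-(4-methoxyphenyl)-1,3-dioxane-4-carbaldehyde | O=C[C@H]1CCO[C@@H](c2ccc(OC)cc2)O1 | intermediate
4 | (1R)-1-[(2R,4R)-2-(4-methoxyphenyl)-1,3-dioxan-4-yl]but-3-enyl diisopinocampheylborinate | C=CC[C@@H](OB([C@H]3C[C@H]4C[C@@H]([C@@H]3C)C4(C)C)[C@H]5C[C@H]6C[C@@H]([C@@H]5C)C6(C)C)[C@H]1CCO[C@@H](c2ccc(OC)cc2)O1 | intermediate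
5 | (1R)-1-[(2R,4R)-2-(4-methoxyphenyl)-1,3-dioxan-4-yl]but-3-en-1-ol | C=CC[C@@H](O)[C@H]1CCO[C@@H](c2ccc(OC)cc2)O1 | intermediate
6 | ethyl 2-acetylpent-4-enoate (racemic; the centre is destroyed in step 4) | C=CCC(C(C)=O)C(=O)OCC | starting material
7 | ethyl 2-diazopent-4-enoate | C=CCC(=[N+]=[N-])C(=O)OCC | intermediate
8 | ethyl (2R)-2-({(1R)-1-[(2R,4R)-2-(4-methoxyphenyl)-1,3-dioxan-4-yl]but-3-enyl}oxy)pent-4-enoate | C=CC[C@@H](O[C@@H](C(=O)OCC)CC=C)[C@H]1CCO[C@@H](c2ccc(OC)cc2)O1 | intermediate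
9 | (2R)-N-methoxy-N-methyl-2-({(1R)-1-[(2R,4R)-2-(4-methoxyphenyl)-1,3-dioxan-4-yl]but-3-enyl}oxy)pent-4-enamide | C=CC[C@@H](O[C@@H](C(=O)N(C)OC)CC=C)[C@H]1CCO[C@@H](c2ccc(OC)cc2)O1 | intermediate
10 | (4R)-4-({(1R)-1-[(2R,4R)-2-(4-methoxyphenyl)-1,3-dioxan-4-yl]but-3-enyl}oxy)hept-6-en-3-one | C=CC[C@@H](O[C@@H](C(=O)CC)CC=C)[C@H]1CCO[C@@H](c2ccc(OC)cc2)O1 | intermediate
11 | (3R,4R)-4-({(1R)-1-[(2R,4R)-2-(4-methoxyphenyl)-1,3-dioxan-4-yl]but-3-enyl}oxy)hept-6-en-3-ol | C=CC[C@@H](O[C@@H]([C@H](O)CC)CC=C)[C@H]1CCO[C@@H](c2ccc(OC)cc2)O1 | intermediate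
12 | (1R)-1-{(2R,7R)-7-[(2R,4R)-2-(4-methoxyphenyl)-1,3-dioxan-4-yl]-2,3,6,7-tetrahydrooxepin-2-yl}propan-1-ol | CC[C@@H](O)[C@H]1CC=CC[C@@H](O1)[C@H]2CCO[C@@H](c3ccc(OC)cc3)O2 | intermediate
13 | (2R,4R)-4-{(2R,7R)-7-[(1S)-1-bromopropyl]-2,3,6,7-tetrahydrooxepin-2-yl}-2-(4-methoxyphenyl)-1,3-dioxane | CC[C@H](Br)[C@H]1CC=CC[C@@H](O1)[C@H]2CCO[C@@H](c3ccc(OC)cc3)O2 | intermediate
14 | (1R)-1-{(2R,7R)-7-[(1S)-1-bromopropyl]-2,3,6,7-tetrahydrooxepin-2-yl}propane-1,3-diol | CC[C@H](Br)[C@H]1CC=CC[C@@H](O1)[C@H](O)CCO | intermediate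
15 | 2-{(1R,3R,5R,6R,8R)-5-bromo-3-[(1S)-1-bromopropyl]-2,7-dioxabicyclo[4.2.1]nonan-8-yl}ethanol | OCC[C@H]1O[C@@H]2C[C@H]1O[C@@H]([C@@H](Br)CC)C[C@H]2Br | intermediate
16 | {(1R,3R,5R,6R,8R)-5-bromo-3-[(1S)-1-bromopropyl]-2,7-dioxabicyclo[4.2.1]nonan-8-yl}acetaldehyde | O=CC[C@H]1O[C@@H]2C[C@H]1O[C@@H]([C@@H](Br)CC)C[C@H]2Br | intermediate
17 | (1R,3R,5R,6R,8R)-5-bromo-3-[(1S)-1-bromopropyl]-8-[(2Z)-5-(triisopropylsilyl)pent-2-en-4-ynyl]-2,7-dioxabicyclo[4.2.1]nonane | CC(C)[Si](C#C/C=C\C[C@H]1O[C@@H]2C[C@H]1O[C@@H]([C@@H](Br)CC)C[C@H]2Br)(C(C)C)C(C)C | intermediate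
18 | (1R,3R,5R,6R,8R)-5-bromo-3-[(1S)-1-bromopropyl]-8-[(2Z)-pent-2-en-4-ynyl]-2,7-dioxabicyclo[4.2.1]nonane | C#C/C=C\C[C@H]1O[C@@H]2C[C@H]1O[C@@H]([C@@H](Br)CC)C[C@H]2Br | target

## Step count and risks

Total step count: 15.
Longest linear sequence: 14 (steps 1–3 and 5–15, from 1). Step 4 is a one-step side branch.

**First risk: step 5, the proposed O–H insertion.**
- The allylic β-hydrogens of the carbenoid may migrate faster than the hindered carbinol is captured.
- The catalyst may be mismatched with the C7 centre, which would give a poor 12R:12S ratio. The two epimers are diastereomers and can be separated on silica.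
- The fallback uses known auxiliary chemistry. It sets out from 5 and comes back at 9.
  - O-alkylation of 5 with bromoacetic acid (NaH, THF, 0 °C → rt) gives {(1R)-1-[(2R,4R)-2-(4-methoxyphenyl)-1,3-dioxan-4-yl]but-3-enyl}oxyacetic acid F1.
  - Activation as the mixed pivalic anhydride (PivCl, Et3N, THF) and acylation of lithiated (S)-4-benzyloxazolidin-2-one gives (4S)-4-benzyl-3-({(1R)-1-[(2R,4R)-2-(4-methoxyphenyl)-1,3-dioxan-4-yl]but-3-enyl}oxyacetyl)oxazolidin-2-one F2.
  - Asymmetric glycolate alkylation (NaN(SiMe3)2, allyl iodide, THF, −78 → −45 °C) goes through the chelated Z-enolate with attack anti to the benzyl group, which sets 12R. It gives (4S)-4-benzyl-3-[(2R)-2-({(1R)-1-[(2R,4R)-2-(4-methoxyphenyl)-1,3-dioxan-4-yl]but-3-enyl}oxy)pent-4-enoyl]oxazolidin-2-one F3.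
  - Aminolysis with MeONHMe·HCl and AlMe3 (CH2Cl2, −10 °C → rt) releases the auxiliary and delivers 9.

**Second risk: step 10, the invertive bromination next to the ring oxygen.**
- The ring oxygen can take part through a three-membered oxonium ion, which leads to retention or a ring-enlarged oxocane bromide.
- Elimination can compete, and the acetal may suffer at 70 °C.
- The fallback separates activation from displacement. It sets out from 12 and comes back at 13.
  - ClCH2SO2Cl and 2,6-lutidine (CH2Cl2, 0 °C) give the isolable (1R)-1-{(2R,7R)-7-[(2R,4R)-2-(4-methoxyphenyl)-1,3-dioxan-4-yl]-2,3,6,7-tetrahydrooxepin-2-yl}propyl chloromethanesulfonate F4.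
  - F4 is then displaced by external bromide (Bu4NBr, toluene, 40–50 °C) in a clean SN2 reaction with inversion to 13.

**Third risk: step 14, the enyne olefination.**
- The β-alkoxy aldehyde may enolise or undergo β-elimination under the lithium reagent.
- The Z:E ratio may erode.
- The fallback builds the enyne by olefination and cross-coupling. It sets out from 16 and comes back at 18.
  - Stork–Zhao olefination ([Ph3PCH2I]I, NaN(SiMe3)2, THF–DMPU, −78 °C) gives (1R,3R,5R,6R,8R)-5-bromo-3-[(1S)-1-bromopropyl]-8-[(2Z)-3-iodoprop-2-enyl]-2,7-dioxabicyclo[4.2.1]nonane F5.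
  - Sonogashira coupling with trimethylsilylacetylene (Pd(PPh3)4, a zerovalent palladium complex, CuI, i-Pr2NH, THF, rt) retains the alkene geometry. It gives (1R,3R,5R,6R,8R)-5-bromo-3-[(1S)-1-bromopropyl]-8-[(2Z)-5-(trimethylsilyl)pent-2-en-4-ynyl]-2,7-dioxabicyclo[4.2.1]nonane F6.
  - K2CO3 in MeOH (0 °C) removes the silyl group to give 18.

## Further compounds

F1 | step 5 | {(1R)-1-[(2R,4R)-2-(4-methoxyphenyl)-1,3-dioxan-4-yl]but-3-enyl}oxyacetic acid | C=CC[C@@H](OCC(=O)O)[C@H]1CCO[C@@H](c2ccc(OC)cc2)O1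
F2 | step 5 | (4S)-4-benzyl-3-({(1R)-1-[(2R,4R)-2-(4-methoxyphenyl)-1,3-dioxan-4-yl]but-3-enyl}oxyacetyl)oxazolidin-2-one | C=CC[C@@H](OCC(=O)N3[C@@H](Cc4ccccc4)COC3=O)[C@H]1CCO[C@@H](c2ccc(OC)cc2)O1
F3 | step 5 | (4S)-4-benzyl-3-[(2R)-2-({(1R)-1-[(2R,4R)-2-(4-methoxyphenyl)-1,3-dioxan-4-yl]but-3-enyl}oxy)pent-4-enoyl]oxazolidin-2-one | C=CC[C@@H](O[C@@H](C(=O)N3[C@@H](Cc4ccccc4)COC3=O)CC=C)[C@H]1CCO[C@@H](c2ccc(OC)cc2)O1
F4 | step 10 | (1R)-1-{(2R,7R)-7-[(2R,4R)-2-(4-methoxyphenyl)-1,3-dioxan-4-yl]-2,3,6,7-tetrahydrooxepin-2-yl}propyl chloromethanesulfonate | CC[C@@H](OS(=O)(=O)CCl)[C@H]1CC=CC[C@@H](O1)[C@H]2CCO[C@@H](c3ccc(OC)cc3)O2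
F5 | step 14 | (1R,3R,5R,6R,8R)-5-bromo-3-[(1S)-1-bromopropyl]-8-[(2Z)-3-iodoprop-2-enyl]-2,7-dioxabicyclo[4.2.1]nonane | I/C=C\C[C@H]1O[C@@H]2C[C@H]1O[C@@H]([C@@H](Br)CC)C[C@H]2Br
F6 | step 14 | (1R,3R,5R,6R,8R)-5-bromo-3-[(1S)-1-bromopropyl]-8-[(2Z)-5-(trimethylsilyl)pent-2-en-4-ynyl]-2,7-dioxabicyclo[4.2.1]nonane | C[Si](C)(C)C#C/C=C\C[C@H]1O[C@@H]2C[C@H]1O[C@@H]([C@@H](Br)CC)C[C@H]2Br
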